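**Retrosynthetic overview**

1. The target is a tetramer (units 1 to 4 from the chain top; every unit 2R,3R; every C4 aryl trans to the C3 oxygen). The last disconnection is the 22 phenolic benzyl ethers (hydrogenolysis).
2. The three C4–C8 interflavan bonds are cut one at a time from the top. Each extension unit becomes a 4β-(2-ethoxyethoxy) flavan donor; the chain end is benzylated (−)-epicatechin.
3. Key disconnection: the C4–O bond of the donors. One new C–O bond-forming step, a gallate-relayed oxidative C4–H etherification of perbenzylated EGCG, gives the galloylated donor (unit 3). Methanolysis of its gallate gives the donor for units 1 and 2, so all gallo units come from EGCG.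
4. No ring is built. All chroman and aryl rings come intact from the two catechins; the only ring formed is the transient dioxolanylium ring of the key step. Order of joining: unit 3 onto unit 4, then unit 2, then unit 1.

Assumption: (−)-EGCG (bulk green-tea catechin) and (−)-epicatechin are taken as the cheap commercial starting materials.

**Route**

Step 1
Reactants: 1 (−)-epigallocatechin 3-O-gallate (EGCG; 2R,3R)
Product: 2 4′,4″-di-O-benzyl-EGCG [(2R,3R)-4′-O-benzyl-3-O-(4-benzyloxy-3,5-dihydroxybenzoyl)epigallocatechin]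
Conditions: BnBr (2.1 equiv), KHCO3 (2.5 equiv), DMF, rt, Ar, dark; aqueous work-up, short silica pad
Reagents that add atoms: benzyl bromide, BrCc1ccccc1
Why: Williamson etherification under hydrogencarbonate, which deprotonates only the two most acidic phenols (the central OH of each pyrogallol ring, pKa near 8 against 9 or more for the others), so the two oxidation-prone pyrogallol units are capped before any carbonate is used; minor regioisomeric ethers need not be removed because they converge on 3 in step 2, and no stereocentre is touched.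

Step 2
Reactants: 2 4′,4″-di-O-benzyl-EGCG
Product: 3 octa-O-benzyl-EGCG [(2R,3R)-5,7,3′,4′,5′-penta-O-benzyl-3-O-(3,4,5-tribenzyloxybenzoyl)epigallocatechin]
Conditions: BnBr (6.6 equiv), K2CO3 (8 equiv), DMF, 0 °C to rt, Ar, dark
Reagents that add atoms: benzyl bromide, BrCc1ccccc1
Why: Williamson etherification of the six remaining phenols (the single aliphatic oxygen is already acylated), and cold oxygen-free DMF avoids C2 epimerisation and autoxidation, so both stereocentres are carried over from the natural product.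

Step 3
Reactants: 3 octa-O-benzyl-EGCG
Product: 5 galloylated donor (2R,3R,4S)-4β-(2-ethoxyethoxy)-octa-O-benzyl-EGCG (C4 ether trans to the C3 ester), via dioxolanylium cation 4 (not isolated)
Conditions: DDQ (2.0 equiv), 2-ethoxyethanol (5 equiv), 4 Å MS, CH2Cl2, 0 °C to rt; then aq. NaHCO3
Reagents that add atoms: 2-ethoxyethanol, CCOCCO
Why: Proposed new method: ester-relayed oxidative C–H etherification, in which DDQ (charge-transfer complex with the 5,7-dibenzyloxy ring A) removes the pseudo-axial 4β-hydride that lies anti-periplanar to the axial 3-O-galloyl group, so the ester carbonyl oxygen closes onto C4 from the α-face as hydride leaves and forms the cis-fused dioxolanylium cation 4; this face-blocked cation can be opened by the alcohol only at benzylic C4 from the β-face (any orthoester formed at the acyl carbon re-ionises under the acidity of the hydroquinone), which sets the new C4 stereocentre as 4β (3,4-trans), keeps the gallate on O3 and shields the product from a second oxidation; the closest known reaction type is the DDQ C4–H alkoxylation of 3-hydroxyflavan benzyl ethers, combined with acyloxonium neighbouring-group participation as in 1,2-trans glycosylation, and it has not been shown on a 3-O-acyl flavan where the ester takes part.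

Step 4
Reactants: 5 galloylated donor
Product: 6 donor (2R,3R,4S)-4β-(2-ethoxyethoxy)-5,7,3′,4′,5′-penta-O-benzylepigallocatechin (free 3-OH)
Conditions: K2CO3 (0.5 equiv), MeOH/THF 1:1, rt to 40 °C (about two thirds of 5; the rest goes to step 6)
Reagents that add atoms: none
Why: Base-catalysed transesterification (methanolysis) cleaves only the acyl C–O bond of the gallate, while the benzyl ethers, the C4 ether and the three stereocentres are inert to methoxide.

Step 5
Reactants: 7 (−)-epicatechin (2R,3R)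
Product: 8 (2R,3R)-5,7,3′,4′-tetra-O-benzylepicatechin (free 3-OH)
Conditions: BnBr (4.4 equiv), K2CO3 (5 equiv), DMF, 0 °C to rt, Ar
Reagents that add atoms: benzyl bromide, BrCc1ccccc1
Why: Williamson etherification that is chemoselective for the four phenols because K2CO3 does not deprotonate the secondary 3-OH; no stereocentre is touched.

Step 6
Reactants: 5 galloylated donor; 8 tetra-O-benzylepicatechin (3 equiv; excess recovered)
Product: 9 dimer [penta-O-benzyl-3-O-(tri-O-benzylgalloyl)epigallocatechin]-(4β→8)-[tetra-O-benzylepicatechin]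
Conditions: TMSOTf (0.1 equiv), CH2Cl2, −78 to −40 °C; Et3N quench
Reagents that add atoms: none
Why: Lewis-acid-promoted Friedel–Crafts flavanylation (SN1 at C4) in which TMSOTf ionises the C4 ether of 5, the neighbouring 3-O-galloyl carbonyl shields the α-face of the transient benzylic cation (anchimeric assistance), and C8 of 8, the most electron-rich and least hindered position of its ring A, attacks C4 from the β-face, which sets the 4β→8 bond (3,4-trans); the excess of 8 outcompetes self-condensation of 5.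

Step 7
Reactants: 6 donor (1.0 equiv; slow addition); 9 dimer (1.3 equiv)
Product: 10 trimer [penta-O-benzylepigallocatechin]-(4β→8)-[penta-O-benzyl-3-O-(tri-O-benzylgalloyl)epigallocatechin]-(4β→8)-[tetra-O-benzylepicatechin]
Conditions: Yb(OTf)3 (1.0 equiv), CH2Cl2, 0 °C to rt
Reagents that add atoms: none
Why: The same Friedel–Crafts flavanylation, in which the transient C4 cation from 6 is attacked by C8 of unit 3 of 9 (the only free C8; every free C6 lies between two benzyloxy groups) on the face anti to both the 2-aryl group and the axial 3-OH, which sets the new C4 stereocentre as 4β.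

Step 8
Reactants: 6 donor (1.0 equiv; slow addition); 10 trimer (1.2 equiv)
Product: 11 tetramer (22 benzyl ethers; three free 3-OH)
Conditions: Yb(OTf)3 (1.0 equiv), CH2Cl2, 0 °C to rt
Reagents that add atoms: none
Why: Friedel–Crafts flavanylation at C8 of the top unit of 10, the only unsubstituted C8 and the least hindered nucleophilic site, with attack anti to the 2-aryl and 3-OH groups of the donor giving the third 4β→8 bond.

Step 9
Reactants: 11 tetramer
Product: 12 target
Conditions: H2 (1 atm), Pd(OH)2/C, THF/MeOH/H2O 20:20:1, rt; filter under Ar, Sephadex LH-20, freeze-dry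
Reagents that add atoms: none
Why: Heterogeneous hydrogenolysis removes the 22 benzyl aryl ethers, while the gallate ester, the interflavan C–C bonds and the ring C ethers are stable to H2 over Pd(OH)2/C at 1 atm and no stereocentre is touched.

**Compound list**

1 | (−)-epigallocatechin 3-O-gallate (2R,3R) | O=C(O[C@@H]1Cc2c(O)cc(O)cc2O[C@@H]1c1cc(O)c(O)c(O)c1)c1cc(O)c(O)c(O)c1 | starting material

2 | 4′,4″-di-O-benzyl-EGCG: (2R,3R)-4′-O-benzyl-3-O-(4-benzyloxy-3,5-dihydroxybenzoyl)epigallocatechin | O=C(O[C@@H]1Cc2c(O)cc(O)cc2O[C@@H]1c1cc(O)c(OCc7ccccc7)c(O)c1)c1cc(O)c(OCc7ccccc7)c(O)c1 | intermediate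

3 | octa-O-benzyl-EGCG: (2R,3R)-5,7,3′,4′,5′-penta-O-benzyl-3-O-(3,4,5-tribenzyloxybenzoyl)epigallocatechin | O=C(O[C@@H]1Cc2c(OCc7ccccc7)cc(OCc7ccccc7)cc2O[C@@H]1c1cc(OCc7ccccc7)c(OCc7ccccc7)c(OCc7ccccc7)c1)c1cc(OCc7ccccc7)c(OCc7ccccc7)c(OCc7ccccc7)c1 | intermediate

4 | dioxolanylium cation (not isolated): 2-(3,4,5-tribenzyloxyphenyl)-1,3-dioxolan-2-ylium ring cis-fused across C3 and C4 of penta-O-benzylepigallocatechin, both C–O bonds on the α-face (counter-ion: hydroquinone monoanion of DDQ) | C1(c8cc(OCc7ccccc7)c(OCc7ccccc7)c(OCc7ccccc7)c8)=[O+][C@@H]2c3c(OCc7ccccc7)cc(OCc7ccccc7)cc3O[C@H](c3cc(OCc7ccccc7)c(OCc7ccccc7)c(OCc7ccccc7)c3)[C@@H]2O1 | intermediate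

5 | galloylated donor: (2R,3R,4S)-4β-(2-ethoxyethoxy)-octa-O-benzyl-EGCG, C4 ether trans to the C3 ester | O=C(O[C@@H]1[C@@H](OCCOCC)c2c(OCc7ccccc7)cc(OCc7ccccc7)cc2O[C@@H]1c1cc(OCc7ccccc7)c(OCc7ccccc7)c(OCc7ccccc7)c1)c1cc(OCc7ccccc7)c(OCc7ccccc7)c(OCc7ccccc7)c1 | intermediate

6 | donor: (2R,3R,4S)-4β-(2-ethoxyethoxy)-5,7,3′,4′,5′-penta-O-benzylepigallocatechin, free 3-OH | O[C@@H]1[C@@H](OCCOCC)c2c(OCc7ccccc7)cc(OCc7ccccc7)cc2O[C@@H]1c1cc(OCc7ccccc7)c(OCc7ccccc7)c(OCc7ccccc7)c1 | intermediate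

7 | (−)-epicatechin (2R,3R) | O[C@@H]1Cc2c(O)cc(O)cc2O[C@@H]1c1ccc(O)c(O)c1 | starting material

8 | (2R,3R)-5,7,3′,4′-tetra-O-benzylepicatechin, free 3-OH | O[C@@H]1Cc2c(OCc7ccccc7)cc(OCc7ccccc7)cc2O[C@@H]1c1ccc(OCc7ccccc7)c(OCc7ccccc7)c1 | intermediate

9 | dimer: [penta-O-benzyl-3-O-(tri-O-benzylgalloyl)epigallocatechin]-(4β→8)-[tetra-O-benzylepicatechin], free 3-OH on the epicatechin unit | O=C(O[C@@H]1[C@@H](c2c(OCc7ccccc7)cc(OCc7ccccc7)c3c2O[C@H](c2ccc(OCc7ccccc7)c(OCc7ccccc7)c2)[C@H](O)C3)c2c(OCc7ccccc7)cc(OCc7ccccc7)cc2O[C@@H]1c1cc(OCc7ccccc7)c(OCc7ccccc7)c(OCc7ccccc7)c1)c1cc(OCc7ccccc7)c(OCc7ccccc7)c(OCc7ccccc7)c1 | intermediate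

10 | trimer: [penta-O-benzylepigallocatechin]-(4β→8)-[penta-O-benzyl-3-O-(tri-O-benzylgalloyl)epigallocatechin]-(4β→8)-[tetra-O-benzylepicatechin] | O=C(O[C@@H]1[C@@H](c2c(OCc7ccccc7)cc(OCc7ccccc7)c3c2O[C@H](c2ccc(OCc7ccccc7)c(OCc7ccccc7)c2)[C@H](O)C3)c2c(OCc7ccccc7)cc(OCc7ccccc7)c([C@H]3c4c(OCc7ccccc7)cc(OCc7ccccc7)cc4O[C@H](c4cc(OCc7ccccc7)c(OCc7ccccc7)c(OCc7ccccc7)c4)[C@@H]3O)c2O[C@@H]1c1cc(OCc7ccccc7)c(OCc7ccccc7)c(OCc7ccccc7)c1)c1cc(OCc7ccccc7)c(OCc7ccccc7)c(OCc7ccccc7)c1 | intermediate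

11 | protected tetramer | O=C(O[C@@H]1[C@@H](c2c(OCc7ccccc7)cc(OCc7ccccc7)c3c2O[C@H](c2ccc(OCc7ccccc7)c(OCc7ccccc7)c2)[C@H](O)C3)c2c(OCc7ccccc7)cc(OCc7ccccc7)c([C@H]3c4c(OCc7ccccc7)cc(OCc7ccccc7)c([C@H]5c6c(OCc7ccccc7)cc(OCc7ccccc7)cc6O[C@H](c6cc(OCc7ccccc7)c(OCc7ccccc7)c(OCc7ccccc7)c6)[C@@H]5O)c4O[C@H](c4cc(OCc7ccccc7)c(OCc7ccccc7)c(OCc7ccccc7)c4)[C@@H]3O)c2O[C@@H]1c1cc(OCc7ccccc7)c(OCc7ccccc7)c(OCc7ccccc7)c1)c1cc(OCc7ccccc7)c(OCc7ccccc7)c(OCc7ccccc7)c1 | intermediate

12 | CNP0305998.1 | O=C(O[C@@H]1[C@@H](c2c(O)cc(O)c3c2O[C@H](c2ccc(O)c(O)c2)[C@H](O)C3)c2c(O)cc(O)c([C@H]3c4c(O)cc(O)c([C@H]5c6c(O)cc(O)cc6O[C@H](c6cc(O)c(O)c(O)c6)[C@@H]5O)c4O[C@H](c4cc(O)c(O)c(O)c4)[C@@H]3O)c2O[C@@H]1c1cc(O)c(O)c(O)c1)c1cc(O)c(O)c(O)c1 | target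

**Step count**

Total step count: 9. Longest linear sequence: 7 steps (1 → 2 → 3 → 5 → 6 → 10 → 11 → 12; the branch through 9 is equally long).

**Three steps most likely to fail**

Step 3 (the proposed new C–H etherification). The electron-withdrawing ester may slow hydride abstraction, and traces of water would divert cation 4 to a hydroxy ester. The fallback uses known chemistry only; it sets out from 3 and comes back to the route at 6 and 5. Methanolysis of the gallate of 3 (K2CO3, MeOH/THF) gives 5,7,3′,4′,5′-penta-O-benzyl-(−)-epigallocatechin F1. The established DDQ/2-ethoxyethanol C4 etherification of this 3-hydroxy flavan (CH2Cl2, rt) gives 6 directly. Steglich esterification of one third of 6 with 3,4,5-tris(benzyloxy)benzoic acid (DCC, DMAP, CH2Cl2) gives 5. This costs one step more than the main route.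

Step 7 (trimer formation). Donor 6 carries its own nucleophilic C8 and can self-condense, and the dimer offers competing C6 sites. The fallback changes the assembly from 1 + 2 to 2 + 2 and also replaces step 8; it sets out from 6 and 9 and comes back at 11. Controlled Lewis-acid self-condensation of 6 (Zn(OTf)2, CH2Cl2, 0 °C, stopped at partial conversion) gives the dimeric donor [penta-O-benzylepigallocatechin]-(4β→8)-[4β-(2-ethoxyethoxy)-penta-O-benzylepigallocatechin] F2. Coupling F2 with 9 (Yb(OTf)3, CH2Cl2) gives 11.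

Step 8 (tetramer formation). This step has the largest nucleophile, the most competing sites, and it cannot tolerate an excess of a self-condensing donor. The fallback blocks C8 of the donor; it sets out from 6 and 10 and comes back at 12. Bromination of 6 (NBS, NaHCO3, CH2Cl2, −78 °C) gives 8-bromo-4β-(2-ethoxyethoxy)-penta-O-benzylepigallocatechin F3, whose most nucleophilic position is capped, so it can be used in excess. Coupling with 10 (TMSOTf, CH2Cl2, −78 °C) gives the 8-bromo tetramer F4 (compound 11 with bromine at C8 of unit 1). Hydrogenolysis with base present (H2, Pd(OH)2/C, Et3N, THF/MeOH/H2O) removes the bromine together with the 22 benzyl groups and gives 12.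

**Further compounds**

F1 | step 3 | (2R,3R)-5,7,3′,4′,5′-penta-O-benzylepigallocatechin | O[C@@H]1Cc2c(OCc7ccccc7)cc(OCc7ccccc7)cc2O[C@@H]1c1cc(OCc7ccccc7)c(OCc7ccccc7)c(OCc7ccccc7)c1

F2 | step 7 | dimeric donor [penta-O-benzylepigallocatechin]-(4β→8)-[4β-(2-ethoxyethoxy)-penta-O-benzylepigallocatechin] | O[C@@H]1[C@@H](OCCOCC)c2c(OCc7ccccc7)cc(OCc7ccccc7)c([C@H]3c4c(OCc7ccccc7)cc(OCc7ccccc7)cc4O[C@H](c4cc(OCc7ccccc7)c(OCc7ccccc7)c(OCc7ccccc7)c4)[C@@H]3O)c2O[C@@H]1c1cc(OCc7ccccc7)c(OCc7ccccc7)c(OCc7ccccc7)c1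

F3 | step 8 | (2R,3R,4S)-8-bromo-4β-(2-ethoxyethoxy)-5,7,3′,4′,5′-penta-O-benzylepigallocatechin | O[C@@H]1[C@@H](OCCOCC)c2c(OCc7ccccc7)cc(OCc7ccccc7)c(Br)c2O[C@@H]1c1cc(OCc7ccccc7)c(OCc7ccccc7)c(OCc7ccccc7)c1

F4 | step 8 | 8-bromo tetramer (compound 11 with Br at C8 of unit 1) | O=C(O[C@@H]1[C@@H](c2c(OCc7ccccc7)cc(OCc7ccccc7)c3c2O[C@H](c2ccc(OCc7ccccc7)c(OCc7ccccc7)c2)[C@H](O)C3)c2c(OCc7ccccc7)cc(OCc7ccccc7)c([C@H]3c4c(OCc7ccccc7)cc(OCc7ccccc7)c([C@H]5c6c(OCc7ccccc7)cc(OCc7ccccc7)c(Br)c6O[C@H](c6cc(OCc7ccccc7)c(OCc7ccccc7)c(OCc7ccccc7)c6)[C@@H]5O)c4O[C@H](c4cc(OCc7ccccc7)c(OCc7ccccc7)c(OCc7ccccc7)c4)[C@@H]3O)c2O[C@@H]1c1cc(OCc7ccccc7)c(OCc7ccccc7)c(OCc7ccccc7)c1)c1cc(OCc7ccccc7)c(OCc7ccccc7)c(OCc7ccccc7)c1
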